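The flask takes 5.0 mM of solid substrate, 1.00 equivalent of capture agent, a larger charge of partner (12.5 mM) and 0.12 mM of catalyst, and a molecule of substrate that reaches solution has two exits, target or trapped intermediate.

| flask | solid substrate | partner | capture agent | catalyst | remark | time |
|---|---|---|---|---|---|---|
| Thursday's | 5 mM | 12.5 mM (fed, over 6.0 s) | 5 mM | 0.12 mM | the very flask that is asked about, followed so far; the fed solution adds 0.25 times the starting volume |  |
| flask | 5.0 mM | 12.5 mM (fed, over 6.0 s) | 5.00 mM | 0.12 mM | the fed solution adds 0.25 times the starting volume | 10 min |

- Thursday's (time / min: target / %, trapped intermediate / %): 0.250: 1.4, 4.1; 0.833: 6.3, 21.6; 1.33: 13.5, 37.2; 2.00: 22.6, 53.5; 3.00: 30.6, 68.5; 4.00: 31.4, 68.6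

(each reading ± 0.5 percentage points)

- every charge counts on the volume at the start, and the solution that is fed holds the whole dose
- solid, in amounts per volume of the solution: solid substrate
- at the start none of the solid substrate is in solution

- how much target there is at 10 min, in percent of the solid substrate charged
- how much trapped intermediate there is at 10 min, in percent of the solid substrate charged

Thursday's last reading sums to 100 %, while capture agent, if each trapped intermediate spends one, still stands at 31.4 %, so solid substrate looks like the limiting reagent. A first estimate of the fork in this flask is the final ratio of trapped intermediate to target, 2.18. That ratio does not hold along the run, however: it reads 3.43 up to 0.833 min, but 1.88 between 2.00 min and 3.00 min.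

A better estimate lets the odds sink with the capture agent left. With partner taken as steady, they are then minus the logarithm of the capture agent's remaining fraction, divided by the target fraction. The last reading gives 3.69 for these capture odds, a selectivity factor: trapped intermediate formed per target formed with one equivalent of capture agent standing. The objection is that 2.00 min gives 3.39, so the figure drifts, and partner, at one per target, falls to 87.4 %, which could contribute.

A second doubt is a slow leak of trapped intermediate into target: trapped intermediate gained 0.1 percentage points in the last minute, with each reading good to 0.5 points, which bounds a leak only loosely. My own reckoning keeps the last reading, 31.4 % and 68.6 %. The forecast differs slightly, at 31.7 % and 68.3 %: “The trapped intermediate shows no clear decay or release into target, so I treat it as essentially stable.”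

The flask gives 31.6 % of target and 68.4 % of trapped intermediate, so the forecast is right within its margin.

    solid substrate ⇌ starting material, rate k1*(cs1 - [starting material]) while solid is left; crystals form when [starting material] > cs1 (solubility = 0.390 mM, k = 0.149 s⁻¹)
    partner + catalyst + open intermediate → catalyst + target (k = 1.15 × 10⁵ L² mol⁻² s⁻¹)
    starting material + catalyst ⇌ catalyst + open intermediate (K = 8.00, k = 1390 L mol⁻¹ s⁻¹)
    open intermediate + capture agent → trapped intermediate (k = 93.8 L mol⁻¹ s⁻¹)

At 1.31 min open intermediate goes to trapped intermediate 2.3 times as fast as to target, and the capture odds times the capture agent left at the reading of 1.33 min give 2.32. The forecast's split does not carry over to a larger capture charge: taking 0.5 equivalent as spent on average, the odds put target at 12.5 % in the neighbour flask with 12 mM of capture agent, which holds 12.9 %.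

The readings are calculated from invented constants, and the scatter is random.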